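TBDPS = tert‑butyldiphenylsilyl. Atom numbers C1–C20 are those of the diterpenoid skeleton (C1–C10 in rings A and B, C11–C16 in the chain, C17 on C8, C18/C19 on C4, C20 on C9).

## Analysis of the target

The target is a bicyclic diterpenoid acid of the halimane type, esterified with a 1,3‑diacylglycerol. Rings A and B form an octalin with a trisubstituted C1=C10 alkene, a gem‑dimethyl group at C4, a ring‑fusion hydrogen at C5, a secondary methyl (C17) at C8 and a quaternary C9 carrying methyl C20 and the C11–C15 chain. C15 is the ester carbonyl on one primary oxygen of glycerol; the other primary oxygen is acetylated and the secondary hydroxyl is free.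

There are five stereocentres: C5 (S), C8 (R) and C9 (R) in the ring system, C13 (R) in the chain and the glycerol carbinol (S). On ring B the C17 methyl and the C11 chain are cis, C20 is trans to C17, and H5 lies on the face of C11 and C17. C13 is two methylenes away from C9 and the glycerol centre is more remote still, so both must come from enantiopure building blocks.

Two groups are sensitive. The C1=C10 alkene can slip to the tetrasubstituted C5=C10 position under strong acid. The glycerol part, with its free secondary hydroxyl, is prone to acyl migration, which would scramble regiochemistry and configuration.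

The hard part is the region around C10: an sp2 carbon between quaternary C9 (next to stereocentre C8) and C5, which is itself next to quaternary C4. The route rests on one feature: C9 is bonded to sp2 C10 of ring A, and its chain can begin as a C9=C11 alkene. An alkenylpalladium at C10 can then insert that alkene in a 6‑exo mode and create the C9–C10 bond, the quaternary centre and ring B in one step.

## Retrosynthetic reasoning

**Glycerol ester (34 ⇐ 33 ⇐ 32 ⇐ 30 + 31).** The acetate and the C15–O ester bond are cut last, because a glycerol with a free secondary hydroxyl should be exposed to as few steps as possible. Acid 30 is joined to the free primary hydroxyl of 31, which supplies the glycerol stereocentre with its diol masked. Unmasking gives 33, and a primary‑selective acetylation gives 34.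

**C15 oxidation level (30 ⇐ 29 ⇐ 28).** The acid is taken back to the silyl ether 28. A protected primary alcohol survives the organometallic, hydride and palladium steps that a carboxyl derivative would not.

**C5–H and the C1=C10 alkene (28 ⇐ 25 ⇐ 24).** The C5–H bond is cut together with a shift of the alkene: 28 is the product of a reductive 1,3‑transposition of the allylic alcohol 25. The forward reaction replaces the C1 oxygen by a diazene with inversion, and the diazene passes its hydrogen to C5 on its own face. C5 is therefore set from C1, and C1 is set by a reagent‑controlled reduction of ketone 24. This is preferred to setting C5 by enolate or hydrogenation chemistry, which would depend on the conformation of a congested ring.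

**C9–C10 bond and ring B (24 ⇐ 23 ⇐ 22).** This is the key disconnection. Cutting C9–C10 opens ring B and turns the quaternary centre into the trisubstituted alkene C9=C11 of iodoenone 22. The forward reaction, an intramolecular alkene insertion of an alkenylpalladium on a chiral bisphosphine, forms the most hindered bond of the molecule while C5 and C10 are still flat. It leaves a C11=C12 alkene (23) that is hydrogenated to 24. The cut is made here and not at C5–C10 or C8–C9 because only this bond joins an sp2 carbon to the quaternary centre.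

**C5–C6 bond and C10–I (22 ⇐ 21 ⇐ 18 + 3).** The iodine is removed to give enone 21. The C5–C6 bond is cut to the primary iodide 18 (as its organolithium) and the vinylogous ester 3. Addition to the carbonyl of 3 followed by hydrolytic transposition places the chain next to the gem‑dimethyl carbon, so C4 is quaternary from the start.

**C11–C12 bond (18 ⇐ 17 ⇐ 9 + 15).** The tether is cut between sp2 C11 and sp3 C12. This puts C8 and C13 on separate fragments, so each can come from one enantiomer of the same lactone. The forward coupling of the alkylzinc from 9 with alkenyl iodide 15 retains the alkene geometry. The chloride in 15 is carried through the coupling and exchanged for iodide afterwards (17 to 18).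

**C9–C20 bond and the (E)‑alkene (15 ⇐ 14 ⇐ 12 ⇐ 11 ⇐ 10).** The methyl on C9 and the iodine on C11 are removed together, leading back to the terminal alkyne 12. A syn carbometalation fixes the (E) geometry that the insertion step needs. The alkyne comes from lactone 10 through lactol 11; the lactone stereocentre becomes C8.

**C12–C15 fragment (9 ⇐ 8 ⇐ 6 ⇐ 5 ⇐ 4).** Iodide 9 is traced to lactone 4. The ring is opened to an amide (5), the liberated hydroxyl (future C15) is silylated (6), and the acyl carbon is reduced to the CH2 that becomes C12 (8). The lactone stereocentre becomes C13.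

**Ring A (3 ⇐ 2 ⇐ 1).** The gem‑dimethyl group is taken off in two enolate methylations, back to 1.

## Alternatives that were turned down

**Alternative 1:** The C8–C17 and C9–C20 bonds are cut on a ring B cyclohexanone. In the forward step a chiral copper catalyst transfers a methyl group from an aluminium reagent to C8 of the 2‑alkylcyclohexenone A1, and the enolate is methylated at C9 to give the 2,2,3‑trisubstituted cyclohexanone A2.
- For it: one catalytic operation installs both methyl groups and both ring stereocentres. The sense of the conjugate addition is well established, and alkylation anti to the new C8 methyl should give the required trans C17/C20 relationship. On control of C8 and C9 this is at least as strong as the chosen cyclisation, probably stronger.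
- Against it: no ring is closed. Aluminium enolates alkylate poorly, so an ate complex or transmetalation is needed. A2 still lacks ring A, which must be annulated at the C10 ketone, already flanked by quaternary C9. That requires attaching quaternary C4 to C5 next to the ketone, forming C1=C10 from a very hindered carbonyl, and setting C5 by enolate chemistry.
- Comparison: the chosen route gives up some certainty at C9, but it has ring A, the gem‑dimethyl group and the whole carbon skeleton in place when ring B closes, and it sets C5 by a stereospecific hydrogen transfer. Alternative 1 would need a long and uncertain annulation after its key step.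

**Alternative 2:** The C1=C10 double bond is cut. In the forward step low‑valent titanium couples the C10 ketone and the C1 aldehyde of keto aldehyde A3 and closes ring A to give A4, which is identical with 28 of the chosen route.
- For it: the alkene is formed directly in its final position, so no transposition and no C1 stereocentre are needed. Closure of a six‑membered ring by carbonyl coupling is well precedented. On the placement of the alkene it is stronger than the chosen route.
- Against it: A3 must already contain C5, C8 and C9, and C5 is an epimerisable centre α to the ketone. The C5–C4 bond joins a tertiary carbon to a quaternary one next to a carbonyl flanked by quaternary C9, and no simple alkylation makes it. The C10 ketone is shielded on both sides, so pinacol coupling would be slow and the aldehyde could be reduced or dimerised first.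
- Comparison: the ending is shorter, but the difficulty moves into the synthesis of A3. The chosen route builds the same crowded C4–C5–C10–C9 array while C5 and C10 are sp2 and pays for it with two extra steps.

**Alternative 3:** The C2–C3 and C4–C5 bonds are cut. In the forward step the ring B diene A5 and Lewis‑acid‑activated methacrolein A6 combine to the formyl cycloadduct A7, closing ring A with the alkene at C1=C10.
- For it: ring A and the alkene arise in one convergent step. The required orientation, with the substituted dienophile carbon bonding to the substituted diene terminus C5, is the electronically preferred one. Either C4 epimer can be used. In ring‑forming economy it is as good as the chosen cyclisation.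
- Against it: C5 is set by the face of the diene that the dienophile chooses, and the only bias is quaternary C9, whose methyl and CH2 substituents differ little. The step joins a quaternary C4 to C5 next to the C9 neopentyl position with an α‑substituted, sluggish dienophile. The Lewis acid may isomerise or polymerise the hindered diene. The formyl group must afterwards be reduced to methyl in two or three steps. A5 itself needs C8 and C9 set first and a vinyl group placed on a hindered ketone.
- Comparison: the chosen route has the gem‑dimethyl group from the first step and controls C5 through C1. Its cost is a longer linear sequence.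

Key step: step 15

Assumption: in step 15 (R)‑BINAP is taken to be the ligand enantiomer whose facial preference agrees with that of the C8 methyl group; the mirror‑image ligand is used in the same procedure if the pairing proves mismatched.

## Route

Step 1
Reactants: 1 3‑ethoxycyclohex‑2‑en‑1‑one
Product: 2 3‑ethoxy‑6‑methylcyclohex‑2‑en‑1‑one (racemic)
Conditions: LiN(i‑Pr)2, THF, −78 °C; MeI, −78 → 0 °C
Reagents that add atoms: iodomethane, CI
Why: Kinetic deprotonation of the vinylogous ester occurs at C6, the saturated α‑position, and the enolate is C‑methylated (Stork–Danheiser alkylation); the new centre is racemic and disappears in step 2.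

Step 2
Reactants: 2 3‑ethoxy‑6‑methylcyclohex‑2‑en‑1‑one
Product: 3 3‑ethoxy‑6,6‑dimethylcyclohex‑2‑en‑1‑one
Conditions: LiN(i‑Pr)2, THF, −78 °C; MeI, −78 °C → rt
Reagents that add atoms: iodomethane, CI
Why: A second kinetic enolisation at the same carbon and methylation give the gem‑dimethyl group that becomes C4 with C18 and C19; after this the carbonyl has no α‑hydrogen on that side, which also prevents enolisation in step 13.

Step 3
Reactants: 4 (S)‑α‑methyl‑γ‑butyrolactone
Product: 5 (2S)‑4‑hydroxy‑N‑methoxy‑N,2‑dimethylbutanamide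
Conditions: MeNH(OMe)·HCl, Me3Al, CH2Cl2, 0 °C → rt
Reagents that add atoms: N,O‑dimethylhydroxylamine hydrochloride, CNOC.Cl
Why: The aluminium amide formed from Me3Al and the amine salt opens the lactone at the acyl carbon (Weinreb aminolysis) without touching the α‑stereocentre, which becomes C13; the hydroxy amide is silylated at once because it relactonises on standing.

Step 4
Reactants: 5 (2S)‑4‑hydroxy‑N‑methoxy‑N,2‑dimethylbutanamide
Product: 6 (2S)‑4‑(tert‑butyldiphenylsilyloxy)‑N‑methoxy‑N,2‑dimethylbutanamide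
Conditions: TBDPSCl, imidazole, DMF, 0 °C → rt
Reagents that add atoms: tert‑butyl(chloro)diphenylsilane, CC(C)(C)[Si](Cl)(c1ccccc1)c1ccccc1
Why: Standard silylation of a primary alcohol; TBDPS is chosen because it withstands t‑BuLi, organozinc, aqueous HCl, hydride and Mitsunobu conditions in the later steps.

Step 5
Reactants: 6 (2S)‑4‑(tert‑butyldiphenylsilyloxy)‑N‑methoxy‑N,2‑dimethylbutanamide
Product: 8 (2S)‑4‑(tert‑butyldiphenylsilyloxy)‑2‑methylbutan‑1‑ol, via aldehyde 7 (not isolated)
Conditions: i‑Bu2AlH, THF, −78 °C; then MeOH, NaBH4, −78 → 0 °C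
Reagents that add atoms: none
Why: i‑Bu2AlH stops at the chelated tetrahedral intermediate of the Weinreb amide, which releases aldehyde 7 on quenching with methanol; NaBH4 reduces it in the same pot before the α‑stereocentre can epimerise.

Step 6
Reactants: 8 (2S)‑4‑(tert‑butyldiphenylsilyloxy)‑2‑methylbutan‑1‑ol
Product: 9 tert‑butyl{[(3S)‑4‑iodo‑3‑methylbutyl]oxy}diphenylsilane
Conditions: I2, PPh3, imidazole, CH2Cl2, 0 °C → rt
Reagents that add atoms: iodine, II
Why: Appel‑type iodination through the alkoxyphosphonium iodide, an SN2 displacement at the primary carbon that does not involve the stereocentre.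

Step 7
Reactants: 10 (R)‑α‑methyl‑γ‑butyrolactone
Product: 11 (3R)‑3‑methyloxolan‑2‑ol (lactol, both anomers)
Conditions: i‑Bu2AlH (1.1 equiv), CH2Cl2, −78 °C
Reagents that add atoms: none
Why: Partial reduction of a γ‑lactone stops at the lactol because the aluminium hemiacetal is stable at −78 °C.

Step 8
Reactants: 11 (3R)‑3‑methyloxolan‑2‑ol
Product: 12 (3R)‑3‑methylpent‑4‑yn‑1‑ol
Conditions: dimethyl (1‑diazo‑2‑oxopropyl)phosphonate, K2CO3, MeOH, 0 °C → rt
Reagents that add atoms: dimethyl (1‑diazo‑2‑oxopropyl)phosphonate, COP(=O)(OC)C(=[N+]=[N-])C(C)=O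
Why: The lactol is in equilibrium with its hydroxy aldehyde, which undergoes Ohira–Bestmann (Seyferth–Gilbert) homologation to the terminal alkyne (future C9≡C11). The mild carbonate base and the low stationary concentration of free aldehyde should leave the α‑methyl stereocentre (future C8) intact.

Step 9
Reactants: 12 (3R)‑3‑methylpent‑4‑yn‑1‑ol
Product: 14 (3R,4E)‑5‑iodo‑3,4‑dimethylpent‑4‑en‑1‑ol, via alkenylalane 13 (not isolated)
Conditions: Me3Al (3 equiv), Cp2ZrCl2 (0.25 equiv), CH2Cl2, 0 °C → rt; then I2, THF, −30 → 0 °C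
Reagents that add atoms: trimethylaluminium, C[Al](C)C; iodine, II
Why: Zirconium‑catalysed carboalumination (Negishi) adds methyl and aluminium syn across the terminal alkyne with methyl on the internal carbon, so iodinolysis with retention gives the (E)‑iodoalkene with C20 in place. The free hydroxyl is carried as its aluminium alkoxide, as with other pentynols.

Step 10
Reactants: 14 (3R,4E)‑5‑iodo‑3,4‑dimethylpent‑4‑en‑1‑ol
Product: 15 (1E,3R)‑5‑chloro‑1‑iodo‑2,3‑dimethylpent‑1‑ene
Conditions: PPh3, N‑chlorosuccinimide, CH2Cl2, 0 °C → rt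
Reagents that add atoms: N‑chlorosuccinimide, O=C1CCC(=O)N1Cl
Why: Chlorodehydroxylation through the alkoxyphosphonium salt (SN2 at C6). A primary chloride is inert to palladium and organozinc in step 11 yet can be exchanged for iodide afterwards, which saves a protection and deprotection.

Step 11
Reactants: 9 tert‑butyl{[(3S)‑4‑iodo‑3‑methylbutyl]oxy}diphenylsilane; 15 (1E,3R)‑5‑chloro‑1‑iodo‑2,3‑dimethylpent‑1‑ene
Product: 17 tert‑butyl{[(3R,5E,7R)‑9‑chloro‑3,6,7‑trimethylnon‑5‑en‑1‑yl]oxy}diphenylsilane, via alkylzinc iodide 16 (not isolated)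
Conditions: 9, Zn, LiCl, THF, 40 °C; then 15, PdCl2(dppf) (5 mol %), THF, rt → 50 °C
Reagents that add atoms: none
Why: Zinc inserts into the primary C–I bond of 9, and the alkylzinc iodide couples with the alkenyl iodide under palladium catalysis (Negishi sp3–sp2 coupling) with retention of alkene geometry, forming C11–C12. The bidentate ligand suppresses β‑hydride elimination and the alkyl chloride does not react.

Step 12
Reactants: 17 tert‑butyl{[(3R,5E,7R)‑9‑chloro‑3,6,7‑trimethylnon‑5‑en‑1‑yl]oxy}diphenylsilane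
Product: 18 tert‑butyl{[(3R,5E,7R)‑9‑iodo‑3,6,7‑trimethylnon‑5‑en‑1‑yl]oxy}diphenylsilane
Conditions: NaI, butan‑2‑one, 80 °C
Reagents that add atoms: sodium iodide, [Na+].[I-]
Why: Finkelstein exchange at the unhindered primary carbon C6, driven by precipitation of NaCl; only the iodide undergoes clean lithium–halogen exchange in step 13.

Step 13
Reactants: 18 tert‑butyl{[(3R,5E,7R)‑9‑iodo‑3,6,7‑trimethylnon‑5‑en‑1‑yl]oxy}diphenylsilane; 3 3‑ethoxy‑6,6‑dimethylcyclohex‑2‑en‑1‑one
Product: 21 3‑[(3R,4E,7R)‑9‑(tert‑butyldiphenylsilyloxy)‑3,4,7‑trimethylnon‑4‑en‑1‑yl]‑4,4‑dimethylcyclohex‑2‑en‑1‑one, via organolithium 19 (not isolated), via carbinol adduct 20 (not isolated)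
Conditions: 18, t‑BuLi (2.1 equiv), Et2O–pentane, −78 °C; then 3, THF, −78 → 0 °C; then 1 M HCl, rt
Reagents that add atoms: water, O
Why: Two equivalents of t‑BuLi convert the primary iodide into organolithium 19, a pent‑4‑enyllithium with no favourable cyclisation mode, which adds 1,2 to the non‑enolisable carbonyl of 3. Aqueous acid then hydrolyses the enol ether with loss of the tertiary hydroxyl (Stork–Danheiser transposition), forming C5–C6 and placing the chain next to the gem‑dimethyl carbon.

Step 14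
Reactants: 21 3‑[(3R,4E,7R)‑9‑(tert‑butyldiphenylsilyloxy)‑3,4,7‑trimethylnon‑4‑en‑1‑yl]‑4,4‑dimethylcyclohex‑2‑en‑1‑one
Product: 22 3‑[(3R,4E,7R)‑9‑(tert‑butyldiphenylsilyloxy)‑3,4,7‑trimethylnon‑4‑en‑1‑yl]‑2‑iodo‑4,4‑dimethylcyclohex‑2‑en‑1‑one
Conditions: I2, pyridine, DMAP (0.2 equiv), CH2Cl2, rt, dark
Reagents that add atoms: iodine, II
Why: α‑Iodination of a cyclic enone with iodine and an amine (Johnson iodination): the amine adds to C5, the enolate is iodinated at C10 and the amine is eliminated. DMAP is included as the stronger nucleophile because C5 is fully substituted, and the isolated trisubstituted alkene should not add iodine irreversibly without a protic nucleophile.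

Step 15
Reactants: 22 3‑[(3R,4E,7R)‑9‑(tert‑butyldiphenylsilyloxy)‑3,4,7‑trimethylnon‑4‑en‑1‑yl]‑2‑iodo‑4,4‑dimethylcyclohex‑2‑en‑1‑one
Product: 23 (7R,8S)‑8‑[(1E,3S)‑5‑(tert‑butyldiphenylsilyloxy)‑3‑methylpent‑1‑en‑1‑yl]‑4,4,7,8‑tetramethyl‑3,4,5,6,7,8‑hexahydronaphthalen‑1(2H)‑one
Conditions: Pd(OAc)2 (10 mol %), (R)‑BINAP (20 mol %), Ag3PO4 (2 equiv), N‑methylpyrrolidone, 80 °C
Reagents that add atoms: none
Why: Pd(OAc)2, a divalent palladium salt, is reduced by the phosphine to zerovalent palladium, which adds oxidatively to the C10–I bond; Ag3PO4 removes iodide, so both phosphorus atoms stay on the cationic alkenylpalladium while the C9=C11 alkene binds. Syn migratory insertion joins C10 to the more substituted C9 in a 6‑exo‑trig closure of ring B and puts palladium on C11; C9 has no hydrogen, so β‑hydride elimination can only take H from C12 and gives the (E)‑C11=C12 alkene. The closest known reaction type is the asymmetric intramolecular 6‑exo Heck cyclisation of alkenyl iodides and triflates onto trisubstituted alkenes, which forms quaternary carbons with Pd(OAc)2, BINAP and a silver salt. The new stereocentre C9 is fixed by the alkene face that inserts. In the chair‑like arrangement of C5–C6–C7–C8–C9 the C8 methyl is pseudo‑equatorial and the alkene stands perpendicular to the plane of the C5=C10 bond, so C11 ends pseudo‑axial and cis to C17 while C20 ends pseudo‑equatorial and trans to C17, as the target requires; the bound BINAP enantiomer is the second control element and is meant to reinforce this bias. The step needs 6‑exo over 7‑endo closure, which the three‑atom tether and the eclipsed Pd–C/C=C geometry secure. It also needs the absence of Pd–H re‑addition that would move the alkene toward C13 (silver salt, cationic pathway) and of C–I reduction (no hydride source). C5 stays sp2, so only one stereocentre is created; C5 is set in step 18.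

Step 16
Reactants: 23 (7R,8S)‑8‑[(1E,3S)‑5‑(tert‑butyldiphenylsilyloxy)‑3‑methylpent‑1‑en‑1‑yl]‑4,4,7,8‑tetramethyl‑3,4,5,6,7,8‑hexahydronaphthalen‑1(2H)‑one
Product: 24 (7R,8R)‑8‑[(3R)‑5‑(tert‑butyldiphenylsilyloxy)‑3‑methylpentyl]‑4,4,7,8‑tetramethyl‑3,4,5,6,7,8‑hexahydronaphthalen‑1(2H)‑one
Conditions: H2 (4 atm), RhCl(PPh3)3 (10 mol %), benzene, rt
Reagents that add atoms: none
Why: RhCl(PPh3)3 hydrogenates the 1,2‑disubstituted C11=C12 alkene and leaves the tetrasubstituted, doubly neopentyl C5=C10 alkene and the ketone untouched (chemoselective homogeneous hydrogenation). No stereocentre is formed; the descriptors at C9 and C13 change only because the neighbouring carbons become saturated.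

Step 17
Reactants: 24 (7R,8R)‑8‑[(3R)‑5‑(tert‑butyldiphenylsilyloxy)‑3‑methylpentyl]‑4,4,7,8‑tetramethyl‑3,4,5,6,7,8‑hexahydronaphthalen‑1(2H)‑one
Product: 25 (1R,7R,8R)‑8‑[(3R)‑5‑(tert‑butyldiphenylsilyloxy)‑3‑methylpentyl]‑4,4,7,8‑tetramethyl‑1,2,3,4,5,6,7,8‑octahydronaphthalen‑1‑ol
Conditions: (S)‑2‑methyl‑CBS‑oxazaborolidine (0.5 equiv), BH3·SMe2, THF, −20 °C
Reagents that add atoms: none
Why: Corey–Bakshi–Shibata reduction: the oxazaborolidine binds the carbonyl lone pair anti to the large alkenyl flank (C10 with quaternary C9) and delivers hydride from coordinated borane to one face. With the (S)‑catalyst and the alkenyl group as the large substituent the (1R)‑carbinol is expected, with the hydroxyl on the face of C20.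

Step 18
Reactants: 25 (1R,7R,8R)‑8‑[(3R)‑5‑(tert‑butyldiphenylsilyloxy)‑3‑methylpentyl]‑4,4,7,8‑tetramethyl‑1,2,3,4,5,6,7,8‑octahydronaphthalen‑1‑ol
Product: 28 tert‑butyl({(3R)‑3‑methyl‑5‑[(1R,2R,4aS)‑1,2,5,5‑tetramethyl‑1,2,3,4,4a,5,6,7‑octahydronaphthalen‑1‑yl]pentyl}oxy)diphenylsilane, via sulfonylhydrazine 26 (not isolated), via allylic diazene 27 (not isolated)
Conditions: 2‑nitrobenzenesulfonylhydrazide, PPh3, DEAD, N‑methylmorpholine, −30 °C → 23 °C
Reagents that add atoms: none
Why: Mitsunobu displacement by the sulfonamide nitrogen inverts C1 (26); on warming, loss of 2‑nitrobenzenesulfinic acid gives monoalkyl diazene 27, which expels N2 in a retro‑ene reaction that passes its hydrogen suprafacially to C5 and moves the alkene to C1=C10 (Myers reductive transposition). Nitrogen sits on the face opposite the former hydroxyl, so H5 arrives on the face of C11 and C17, which is the (5S) configuration.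

Step 19
Reactants: 28 tert‑butyl({(3R)‑3‑methyl‑5‑[(1R,2R,4aS)‑1,2,5,5‑tetramethyl‑1,2,3,4,4a,5,6,7‑octahydronaphthalen‑1‑yl]pentyl}oxy)diphenylsilane
Product: 29 (3R)‑3‑methyl‑5‑[(1R,2R,4aS)‑1,2,5,5‑tetramethyl‑1,2,3,4,4a,5,6,7‑octahydronaphthalen‑1‑yl]pentan‑1‑ol
Conditions: Bu4NF, THF, rt
Reagents that add atoms: none
Why: Fluoride cleaves the Si–O bond of the primary silyl ether; the alkene and the stereocentres are not involved.

Step 20
Reactants: 29 (3R)‑3‑methyl‑5‑[(1R,2R,4aS)‑1,2,5,5‑tetramethyl‑1,2,3,4,4a,5,6,7‑octahydronaphthalen‑1‑yl]pentan‑1‑ol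
Product: 30 (3R)‑3‑methyl‑5‑[(1R,2R,4aS)‑1,2,5,5‑tetramethyl‑1,2,3,4,4a,5,6,7‑octahydronaphthalen‑1‑yl]pentanoic acid
Conditions: TEMPO (0.2 equiv), PhI(OAc)2 (2.2 equiv), MeCN–H2O, rt
Reagents that add atoms: water, O
Why: The oxoammonium ion from TEMPO oxidises the primary alcohol to the aldehyde, whose hydrate is oxidised on to the acid in the aqueous medium. The conditions do not affect the trisubstituted alkene, and C14 is a methylene, so nothing can epimerise.

Step 21
Reactants: 30 (3R)‑3‑methyl‑5‑[(1R,2R,4aS)‑1,2,5,5‑tetramethyl‑1,2,3,4,4a,5,6,7‑octahydronaphthalen‑1‑yl]pentanoic acid; 31 (R)‑solketal, [(4R)‑2,2‑dimethyl‑1,3‑dioxolan‑4‑yl]methanol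
Product: 32 [(4S)‑2,2‑dimethyl‑1,3‑dioxolan‑4‑yl]methyl (3R)‑3‑methyl‑5‑[(1R,2R,4aS)‑1,2,5,5‑tetramethyl‑1,2,3,4,4a,5,6,7‑octahydronaphthalen‑1‑yl]pentanoate
Conditions: EDC·HCl, DMAP, CH2Cl2, 0 °C → rt
Reagents that add atoms: none
Why: Carbodiimide/DMAP (Steglich) esterification of the acid with the primary hydroxyl of 31. The glycerol stereocentre is held in the acetonide and is not involved; its descriptor changes from R to S only because the substituent priorities change.

Step 22
Reactants: 32 [(4S)‑2,2‑dimethyl‑1,3‑dioxolan‑4‑yl]methyl (3R)‑3‑methyl‑5‑[(1R,2R,4aS)‑1,2,5,5‑tetramethyl‑1,2,3,4,4a,5,6,7‑octahydronaphthalen‑1‑yl]pentanoate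
Product: 33 (2S)‑2,3‑dihydroxypropyl (3R)‑3‑methyl‑5‑[(1R,2R,4aS)‑1,2,5,5‑tetramethyl‑1,2,3,4,4a,5,6,7‑octahydronaphthalen‑1‑yl]pentanoate
Conditions: AcOH–H2O (4:1), 40 °C
Reagents that add atoms: none
Why: Mild aqueous acid hydrolyses the terminal isopropylidene acetal to the 1,2‑diol. Acetic acid is too weak to protonate the C1=C10 alkene, and acid‑catalysed acyl migration should be slow at this temperature.

Step 23
Reactants: 33 (2S)‑2,3‑dihydroxypropyl (3R)‑3‑methyl‑5‑[(1R,2R,4aS)‑1,2,5,5‑tetramethyl‑1,2,3,4,4a,5,6,7‑octahydronaphthalen‑1‑yl]pentanoate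
Product: 34 (2S)‑3‑(acetyloxy)‑2‑hydroxypropyl (3R)‑3‑methyl‑5‑[(1R,2R,4aS)‑1,2,5,5‑tetramethyl‑1,2,3,4,4a,5,6,7‑octahydronaphthalen‑1‑yl]pentanoate (CNP0317518.1)
Conditions: AcCl (1.05 equiv), 2,4,6‑collidine, CH2Cl2, −78 °C
Reagents that add atoms: acetyl chloride, CC(Cl)=O
Why: At −78 °C acetyl chloride with the hindered base 2,4,6‑collidine acylates the primary hydroxyl of a 1,2‑diol much faster than the secondary one (selective monoacylation). The weakly basic, non‑nucleophilic medium should not promote acyl migration.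

## Compound list

1 | 3‑ethoxycyclohex‑2‑en‑1‑one | CCOC1=CC(=O)CCC1 | starting material
2 | 3‑ethoxy‑6‑methylcyclohex‑2‑en‑1‑one (racemic) | CCOC1=CC(=O)C(C)CC1 | intermediate
3 | 3‑ethoxy‑6,6‑dimethylcyclohex‑2‑en‑1‑one | CCOC1=CC(=O)C(C)(C)CC1 | intermediate
4 | (S)‑α‑methyl‑γ‑butyrolactone, (3S)‑3‑methyloxolan‑2‑one | C[C@H]1CCOC1=O | starting material
5 | (2S)‑4‑hydroxy‑N‑methoxy‑N,2‑dimethylbutanamide | CON(C)C(=O)[C@@H](C)CCO | intermediate
6 | (2S)‑4‑(tert‑butyldiphenylsilyloxy)‑N‑methoxy‑N,2‑dimethylbutanamide | CON(C)C(=O)[C@@H](C)CCO[Si](c1ccccc1)(c1ccccc1)C(C)(C)C | intermediate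
7 | (2S)‑4‑(tert‑butyldiphenylsilyloxy)‑2‑methylbutanal | O=C[C@@H](C)CCO[Si](c1ccccc1)(c1ccccc1)C(C)(C)C | intermediate
8 | (2S)‑4‑(tert‑butyldiphenylsilyloxy)‑2‑methylbutan‑1‑ol | OC[C@@H](C)CCO[Si](c1ccccc1)(c1ccccc1)C(C)(C)C | intermediate
9 | tert‑butyl{[(3S)‑4‑iodo‑3‑methylbutyl]oxy}diphenylsilane | IC[C@@H](C)CCO[Si](c1ccccc1)(c1ccccc1)C(C)(C)C | intermediate
10 | (R)‑α‑methyl‑γ‑butyrolactone, (3R)‑3‑methyloxolan‑2‑one | C[C@@H]1CCOC1=O | starting material
11 | (3R)‑3‑methyloxolan‑2‑ol (both anomers) | C[C@@H]1CCOC1O | intermediate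
12 | (3R)‑3‑methylpent‑4‑yn‑1‑ol | C#C[C@H](C)CCO | intermediate
13 | [(1E,3R)‑5‑(dimethylalumanyloxy)‑2,3‑dimethylpent‑1‑en‑1‑yl]dimethylalumane | C[Al](C)OCC[C@@H](C)/C(C)=C/[Al](C)C | intermediate
14 | (3R,4E)‑5‑iodo‑3,4‑dimethylpent‑4‑en‑1‑ol | OCC[C@@H](C)/C(C)=C/I | intermediate
15 | (1E,3R)‑5‑chloro‑1‑iodo‑2,3‑dimethylpent‑1‑ene | ClCC[C@@H](C)/C(C)=C/I | intermediate
16 | [(2S)‑4‑(tert‑butyldiphenylsilyloxy)‑2‑methylbutyl]zinc iodide | I[Zn]C[C@@H](C)CCO[Si](c1ccccc1)(c1ccccc1)C(C)(C)C | intermediate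
17 | tert‑butyl{[(3R,5E,7R)‑9‑chloro‑3,6,7‑trimethylnon‑5‑en‑1‑yl]oxy}diphenylsilane | CC(C)(C)[Si](c1ccccc1)(c1ccccc1)OCC[C@H](C)C/C=C(C)/[C@H](C)CCCl | intermediate
18 | tert‑butyl{[(3R,5E,7R)‑9‑iodo‑3,6,7‑trimethylnon‑5‑en‑1‑yl]oxy}diphenylsilane | CC(C)(C)[Si](c1ccccc1)(c1ccccc1)OCC[C@H](C)C/C=C(C)/[C@H](C)CCI | intermediate
19 | [(3R,4E,7R)‑9‑(tert‑butyldiphenylsilyloxy)‑3,4,7‑trimethylnon‑4‑en‑1‑yl]lithium | CC(C)(C)[Si](c1ccccc1)(c1ccccc1)OCC[C@H](C)C/C=C(C)/[C@H](C)CC[Li] | intermediate
20 | 1‑[(3R,4E,7R)‑9‑(tert‑butyldiphenylsilyloxy)‑3,4,7‑trimethylnon‑4‑en‑1‑yl]‑3‑ethoxy‑6,6‑dimethylcyclohex‑2‑en‑1‑ol (both carbinol epimers; lithium alkoxide in the flask) | CC(C)(C)[Si](c1ccccc1)(c1ccccc1)OCC[C@H](C)C/C=C(C)/[C@H](C)CCC1(O)C=C(OCC)CCC1(C)C | intermediate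
21 | 3‑[(3R,4E,7R)‑9‑(tert‑butyldiphenylsilyloxy)‑3,4,7‑trimethylnon‑4‑en‑1‑yl]‑4,4‑dimethylcyclohex‑2‑en‑1‑one | CC(C)(C)[Si](c1ccccc1)(c1ccccc1)OCC[C@H](C)C/C=C(C)/[C@H](C)CCC1=CC(=O)CCC1(C)C | intermediate
22 | 3‑[(3R,4E,7R)‑9‑(tert‑butyldiphenylsilyloxy)‑3,4,7‑trimethylnon‑4‑en‑1‑yl]‑2‑iodo‑4,4‑dimethylcyclohex‑2‑en‑1‑one | CC(C)(C)[Si](c1ccccc1)(c1ccccc1)OCC[C@H](C)C/C=C(C)/[C@H](C)CCC1=C(I)C(=O)CCC1(C)C | intermediate
23 | (7R,8S)‑8‑[(1E,3S)‑5‑(tert‑butyldiphenylsilyloxy)‑3‑methylpent‑1‑en‑1‑yl]‑4,4,7,8‑tetramethyl‑3,4,5,6,7,8‑hexahydronaphthalen‑1(2H)‑one | CC(C)(C)[Si](c1ccccc1)(c1ccccc1)OCC[C@H](C)/C=C/[C@@]1(C)C2=C(CC[C@H]1C)C(C)(C)CCC2=O | intermediate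
24 | (7R,8R)‑8‑[(3R)‑5‑(tert‑butyldiphenylsilyloxy)‑3‑methylpentyl]‑4,4,7,8‑tetramethyl‑3,4,5,6,7,8‑hexahydronaphthalen‑1(2H)‑one | CC(C)(C)[Si](c1ccccc1)(c1ccccc1)OCC[C@H](C)CC[C@@]1(C)C2=C(CC[C@H]1C)C(C)(C)CCC2=O | intermediate
25 | (1R,7R,8R)‑8‑[(3R)‑5‑(tert‑butyldiphenylsilyloxy)‑3‑methylpentyl]‑4,4,7,8‑tetramethyl‑1,2,3,4,5,6,7,8‑octahydronaphthalen‑1‑ol | CC(C)(C)[Si](c1ccccc1)(c1ccccc1)OCC[C@H](C)CC[C@@]1(C)C2=C(CC[C@H]1C)C(C)(C)CC[C@H]2O | intermediate
26 | N‑[(1S,7R,8R)‑8‑{(3R)‑5‑(tert‑butyldiphenylsilyloxy)‑3‑methylpentyl}‑4,4,7,8‑tetramethyl‑1,2,3,4,5,6,7,8‑octahydronaphthalen‑1‑yl]‑2‑nitrobenzenesulfonohydrazide (alkylated on the sulfonamide nitrogen) | CC(C)(C)[Si](c1ccccc1)(c1ccccc1)OCC[C@H](C)CC[C@@]1(C)C2=C(CC[C@H]1C)C(C)(C)CC[C@@H]2N(N)S(=O)(=O)c1ccccc1[N+](=O)[O-] | intermediate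
27 | [(1S,7R,8R)‑8‑{(3R)‑5‑(tert‑butyldiphenylsilyloxy)‑3‑methylpentyl}‑4,4,7,8‑tetramethyl‑1,2,3,4,5,6,7,8‑octahydronaphthalen‑1‑yl]diazene | CC(C)(C)[Si](c1ccccc1)(c1ccccc1)OCC[C@H](C)CC[C@@]1(C)C2=C(CC[C@H]1C)C(C)(C)CC[C@@H]2N=N | intermediate
28 | tert‑butyl({(3R)‑3‑methyl‑5‑[(1R,2R,4aS)‑1,2,5,5‑tetramethyl‑1,2,3,4,4a,5,6,7‑octahydronaphthalen‑1‑yl]pentyl}oxy)diphenylsilane | CC(C)(C)[Si](c1ccccc1)(c1ccccc1)OCC[C@H](C)CC[C@@]1(C)C2=CCCC(C)(C)[C@@H]2CC[C@H]1C | intermediate
29 | (3R)‑3‑methyl‑5‑[(1R,2R,4aS)‑1,2,5,5‑tetramethyl‑1,2,3,4,4a,5,6,7‑octahydronaphthalen‑1‑yl]pentan‑1‑ol | OCC[C@H](C)CC[C@@]1(C)C2=CCCC(C)(C)[C@@H]2CC[C@H]1C | intermediate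
30 | (3R)‑3‑methyl‑5‑[(1R,2R,4aS)‑1,2,5,5‑tetramethyl‑1,2,3,4,4a,5,6,7‑octahydronaphthalen‑1‑yl]pentanoic acid | OC(=O)C[C@H](C)CC[C@@]1(C)C2=CCCC(C)(C)[C@@H]2CC[C@H]1C | intermediate
31 | (R)‑solketal, [(4R)‑2,2‑dimethyl‑1,3‑dioxolan‑4‑yl]methanol | CC1(C)OC[C@H](O1)CO | starting material
32 | [(4S)‑2,2‑dimethyl‑1,3‑dioxolan‑4‑yl]methyl (3R)‑3‑methyl‑5‑[(1R,2R,4aS)‑1,2,5,5‑tetramethyl‑1,2,3,4,4a,5,6,7‑octahydronaphthalen‑1‑yl]pentanoate | CC1(C)OC[C@H](O1)COC(=O)C[C@H](C)CC[C@@]1(C)C2=CCCC(C)(C)[C@@H]2CC[C@H]1C | intermediate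
33 | (2S)‑2,3‑dihydroxypropyl (3R)‑3‑methyl‑5‑[(1R,2R,4aS)‑1,2,5,5‑tetramethyl‑1,2,3,4,4a,5,6,7‑octahydronaphthalen‑1‑yl]pentanoate | OC[C@H](O)COC(=O)C[C@H](C)CC[C@@]1(C)C2=CCCC(C)(C)[C@@H]2CC[C@H]1C | intermediate
34 | (2S)‑3‑(acetyloxy)‑2‑hydroxypropyl (3R)‑3‑methyl‑5‑[(1R,2R,4aS)‑1,2,5,5‑tetramethyl‑1,2,3,4,4a,5,6,7‑octahydronaphthalen‑1‑yl]pentanoate (CNP0317518.1) | CC(=O)OC[C@H](O)COC(=O)C[C@H](C)CC[C@@]1(C)C2=CCCC(C)(C)[C@@H]2CC[C@H]1C | target

## Step count and least certain steps

Total: 23 steps. Longest linear sequence: 17 steps (from lactone 10 through steps 7–23; the branch from lactone 4 through steps 3–6 and 11–23 has the same length).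

**Step 15 (key step).** The most likely failure is poor facial selectivity at C9. The preference of the C8 methyl for the pseudo‑equatorial position is small, and it is not known in advance which BINAP enantiomer reinforces it. Two further risks are re‑addition of the palladium hydride, which would move the new alkene toward C13 and erase that stereocentre, and reductive loss of iodine.
Fallback: the C1 reduction is moved ahead of the cyclisation, so that a stereocentre next to C10 directs the insertion instead of the ligand. Iodoenone 22 is reduced with (S)‑2‑methyl‑CBS‑oxazaborolidine and catecholborane to (1R)‑3‑[(3R,4E,7R)‑9‑(tert‑butyldiphenylsilyloxy)‑3,4,7‑trimethylnon‑4‑en‑1‑yl]‑2‑iodo‑4,4‑dimethylcyclohex‑2‑en‑1‑ol F1; 2‑iodoenones of this kind are standard substrates for that reduction. Cyclisation of F1 with Pd(OAc)2, PPh3 and Ag2CO3 in acetonitrile should give (1R,7R,8S)‑8‑[(1E,3S)‑5‑(tert‑butyldiphenylsilyloxy)‑3‑methylpent‑1‑en‑1‑yl]‑4,4,7,8‑tetramethyl‑1,2,3,4,5,6,7,8‑octahydronaphthalen‑1‑ol F2. The pseudo‑axial C1 hydroxyl and a pseudo‑axial C11 cannot share a face, which pushes C11 to the face of C17. Hydrogenation of F2 with H2 and RhCl(PPh3)3 returns to the route at 25.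

**Step 14.** Addition of the amine to the fully substituted C5, next to quaternary C4, may be too slow. Iodine would then react at C2 through the enol or with the trisubstituted C9=C11 alkene.
Fallback: the iodine is introduced before the tether. Vinylogous ester 3 is iodinated at its electron‑rich α‑carbon with N‑iodosuccinimide to 3‑ethoxy‑2‑iodo‑6,6‑dimethylcyclohex‑2‑en‑1‑one F3. Organolithium 19, made from 18 as in step 13, is transmetalated with CeCl3 to dichloro[(3R,4E,7R)‑9‑(tert‑butyldiphenylsilyloxy)‑3,4,7‑trimethylnon‑4‑en‑1‑yl]cerium F4, which is less prone to halogen–metal exchange. It adds to F3 to give 1‑[(3R,4E,7R)‑9‑(tert‑butyldiphenylsilyloxy)‑3,4,7‑trimethylnon‑4‑en‑1‑yl]‑3‑ethoxy‑2‑iodo‑6,6‑dimethylcyclohex‑2‑en‑1‑ol F5, and acid hydrolysis of F5 returns to the route at 22.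

**Step 17.** Hydride has to reach C1 from the face that the pseudo‑axial C11 chain on C9 shields. The catalyst therefore works against the substrate, and the reduction may be slow or give both carbinol epimers.
Fallback: the substrate's own preference is accepted and the centre is then inverted. Reduction of 24 with NaBH4 and CeCl3 in methanol should give mainly (1S,7R,8R)‑8‑[(3R)‑5‑(tert‑butyldiphenylsilyloxy)‑3‑methylpentyl]‑4,4,7,8‑tetramethyl‑1,2,3,4,5,6,7,8‑octahydronaphthalen‑1‑ol F6. Mitsunobu reaction of F6 with 4‑nitrobenzoic acid, PPh3 and DIAD gives (1R,7R,8R)‑8‑[(3R)‑5‑(tert‑butyldiphenylsilyloxy)‑3‑methylpentyl]‑4,4,7,8‑tetramethyl‑1,2,3,4,5,6,7,8‑octahydronaphthalen‑1‑yl 4‑nitrobenzoate F7, and methanolysis with K2CO3 returns to the route at 25. The fallback for step 15 also removes this problem, because there the reduction is carried out before C9 exists.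

**Step 18.** The Mitsunobu displacement at C1, a secondary carbinol beside a tetrasubstituted alkene and a quaternary carbon, may be slower than the thermal decomposition of the sulfonylhydrazide, or it may give elimination to a diene.
Fallback: the diazene is reached by reduction and not by substitution. Ketone 24 is condensed with 4‑methylbenzenesulfonylhydrazide (ethanol, catalytic acetic acid) to N′‑[(7R,8R)‑8‑{(3R)‑5‑(tert‑butyldiphenylsilyloxy)‑3‑methylpentyl}‑4,4,7,8‑tetramethyl‑3,4,5,6,7,8‑hexahydronaphthalen‑1(2H)‑ylidene]‑4‑methylbenzenesulfonohydrazide F8. Reduction of F8 with catecholborane, followed by sodium acetate and warming, delivers hydride to C1 from the less hindered face of C20. Loss of sulfinate then gives diazene 27, which collapses to 28, where the route is rejoined. Here C5 is under substrate control, and the expected sense is the required one.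

**Step 22.** Acyl migration between the glycerol oxygens during or after acetonide cleavage would give the 2‑acyl isomer and, after a second migration, erode the glycerol configuration. A shift of the C1=C10 alkene under acid is a smaller risk.
Fallback: the diol stage is avoided. Acid 30 is esterified (EDC·HCl, DMAP) with (R)‑glycidol to [(2S)‑oxiran‑2‑yl]methyl (3R)‑3‑methyl‑5‑[(1R,2R,4aS)‑1,2,5,5‑tetramethyl‑1,2,3,4,4a,5,6,7‑octahydronaphthalen‑1‑yl]pentanoate F9. The epoxide of F9 is opened at its terminal carbon by acetic acid with a catalytic tetraethylammonium bromide, which gives 34 directly and also replaces step 23.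

## Further compounds

F1 | step 15 | (1R)‑3‑[(3R,4E,7R)‑9‑(tert‑butyldiphenylsilyloxy)‑3,4,7‑trimethylnon‑4‑en‑1‑yl]‑2‑iodo‑4,4‑dimethylcyclohex‑2‑en‑1‑ol | CC(C)(C)[Si](c1ccccc1)(c1ccccc1)OCC[C@H](C)C/C=C(C)/[C@H](C)CCC1=C(I)[C@H](O)CCC1(C)C
F2 | step 15 | (1R,7R,8S)‑8‑[(1E,3S)‑5‑(tert‑butyldiphenylsilyloxy)‑3‑methylpent‑1‑en‑1‑yl]‑4,4,7,8‑tetramethyl‑1,2,3,4,5,6,7,8‑octahydronaphthalen‑1‑ol | CC(C)(C)[Si](c1ccccc1)(c1ccccc1)OCC[C@H](C)/C=C/[C@@]1(C)C2=C(CC[C@H]1C)C(C)(C)CC[C@H]2O
F3 | step 14 | 3‑ethoxy‑2‑iodo‑6,6‑dimethylcyclohex‑2‑en‑1‑one | CCOC1=C(I)C(=O)C(C)(C)CC1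
F4 | step 14 | dichloro[(3R,4E,7R)‑9‑(tert‑butyldiphenylsilyloxy)‑3,4,7‑trimethylnon‑4‑en‑1‑yl]cerium | CC(C)(C)[Si](c1ccccc1)(c1ccccc1)OCC[C@H](C)C/C=C(C)/[C@H](C)CC[Ce](Cl)Cl
F5 | step 14 | 1‑[(3R,4E,7R)‑9‑(tert‑butyldiphenylsilyloxy)‑3,4,7‑trimethylnon‑4‑en‑1‑yl]‑3‑ethoxy‑2‑iodo‑6,6‑dimethylcyclohex‑2‑en‑1‑ol | CC(C)(C)[Si](c1ccccc1)(c1ccccc1)OCC[C@H](C)C/C=C(C)/[C@H](C)CCC1(O)C(I)=C(OCC)CCC1(C)C
F6 | step 17 | (1S,7R,8R)‑8‑[(3R)‑5‑(tert‑butyldiphenylsilyloxy)‑3‑methylpentyl]‑4,4,7,8‑tetramethyl‑1,2,3,4,5,6,7,8‑octahydronaphthalen‑1‑ol | CC(C)(C)[Si](c1ccccc1)(c1ccccc1)OCC[C@H](C)CC[C@@]1(C)C2=C(CC[C@H]1C)C(C)(C)CC[C@@H]2O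
F7 | step 17 | (1R,7R,8R)‑8‑[(3R)‑5‑(tert‑butyldiphenylsilyloxy)‑3‑methylpentyl]‑4,4,7,8‑tetramethyl‑1,2,3,4,5,6,7,8‑octahydronaphthalen‑1‑yl 4‑nitrobenzoate | CC(C)(C)[Si](c1ccccc1)(c1ccccc1)OCC[C@H](C)CC[C@@]1(C)C2=C(CC[C@H]1C)C(C)(C)CC[C@H]2OC(=O)c1ccc(cc1)[N+](=O)[O-]
F8 | step 18 | N′‑[(7R,8R)‑8‑{(3R)‑5‑(tert‑butyldiphenylsilyloxy)‑3‑methylpentyl}‑4,4,7,8‑tetramethyl‑3,4,5,6,7,8‑hexahydronaphthalen‑1(2H)‑ylidene]‑4‑methylbenzenesulfonohydrazide | CC(C)(C)[Si](c1ccccc1)(c1ccccc1)OCC[C@H](C)CC[C@@]1(C)C2=C(CC[C@H]1C)C(C)(C)CCC2=NNS(=O)(=O)c1ccc(C)cc1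
F9 | step 22 | [(2S)‑oxiran‑2‑yl]methyl (3R)‑3‑methyl‑5‑[(1R,2R,4aS)‑1,2,5,5‑tetramethyl‑1,2,3,4,4a,5,6,7‑octahydronaphthalen‑1‑yl]pentanoate | C1[C@H](O1)COC(=O)C[C@H](C)CC[C@@]1(C)C2=CCCC(C)(C)[C@@H]2CC[C@H]1C
A1 | alternative 1 | 2‑[(3R)‑5‑(tert‑butyldiphenylsilyloxy)‑3‑methylpentyl]cyclohex‑2‑en‑1‑one | CC(C)(C)[Si](c1ccccc1)(c1ccccc1)OCC[C@H](C)CCC1=CCCCC1=O
A2 | alternative 1 | (2R,3R)‑2‑[(3R)‑5‑(tert‑butyldiphenylsilyloxy)‑3‑methylpentyl]‑2,3‑dimethylcyclohexan‑1‑one | CC(C)(C)[Si](c1ccccc1)(c1ccccc1)OCC[C@H](C)CC[C@@]1(C)C(=O)CCC[C@H]1C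
A3 | alternative 2 | 4‑[(1S,3R,4R)‑3‑{(3R)‑5‑(tert‑butyldiphenylsilyloxy)‑3‑methylpentyl}‑3,4‑dimethyl‑2‑oxocyclohexyl]‑4‑methylpentanal | CC(C)(C)[Si](c1ccccc1)(c1ccccc1)OCC[C@H](C)CC[C@@]1(C)C(=O)[C@@H](CC[C@H]1C)C(C)(C)CCC=O
A4 | alternative 2 | tert‑butyl({(3R)‑3‑methyl‑5‑[(1R,2R,4aS)‑1,2,5,5‑tetramethyl‑1,2,3,4,4a,5,6,7‑octahydronaphthalen‑1‑yl]pentyl}oxy)diphenylsilane (identical with 28) | CC(C)(C)[Si](c1ccccc1)(c1ccccc1)OCC[C@H](C)CC[C@@]1(C)C2=CCCC(C)(C)[C@@H]2CC[C@H]1C
A5 | alternative 3 | tert‑butyl({(3R)‑5‑[(1R,6R)‑2‑ethenyl‑1,6‑dimethylcyclohex‑2‑en‑1‑yl]‑3‑methylpentyl}oxy)diphenylsilane | CC(C)(C)[Si](c1ccccc1)(c1ccccc1)OCC[C@H](C)CC[C@@]1(C)C(C=C)=CCC[C@H]1C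
A6 | alternative 3 | methacrolein (2‑methylprop‑2‑enal) | CC(=C)C=O
A7 | alternative 3 | (1R,5R,6R,8aR)‑5‑[(3R)‑5‑(tert‑butyldiphenylsilyloxy)‑3‑methylpentyl]‑1,5,6‑trimethyl‑1,2,3,5,6,7,8,8a‑octahydronaphthalene‑1‑carbaldehyde | CC(C)(C)[Si](c1ccccc1)(c1ccccc1)OCC[C@H](C)CC[C@@]1(C)C2=CCC[C@@](C)(C=O)[C@@H]2CC[C@H]1C
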